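## Analysis of the target

The target is a flavanone. A benzene ring A is fused to a dihydropyranone ring C (O1, C2, C3, C4, C4a, C8a), and C2 carries the 4-hydroxyphenyl ring B. Ring A is hexasubstituted: C4a bears the C4 ketone, C5 a hydroxyl, C6 the prenyl group, C7 a hydroxyl, C8 a methyl group and C8a the ring oxygen O1. C2 is the only stereocenter and is S.

The C2–O1 bond is benzylic and beta to the ketone. Base can therefore open ring C by a retro-oxa-Michael reaction to an achiral chalcone, and a free 4'-phenoxide can expel O1 through a quinone methide; both pathways racemise C2. The prenyl alkene lies between two phenols, so acid closes it onto either oxygen to a dimethylchroman, and it does not tolerate hydrogenation or electrophilic oxidants.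

The real difficulty is the regiochemistry of ring A. In a phloroglucinol-type ketone both ortho hydroxyls can become O1, so the 8-methyl-6-prenyl and 6-methyl-8-prenyl series form side by side, and C-alkylation of such rings is unselective. The strategy rests on O5 being peri to the C4 carbonyl: a metal bound to that carbonyl reaches C5–H through a five-membered chelate, so O5 can be omitted at first and inserted later. Without O5, ring A comes from a 2-methylresorcinol ketone whose single ortho hydroxyl lies next to the methyl group. Ring C then closes in one sense only, and C6 remains the only free position of ring A for the prenyl group.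

## Retrosynthetic reasoning

**O4'–Si.** Target 22 is traced back to its 4'-triisopropylsilyl ether 21. Keeping O4' silylated until the end closes the quinone methide pathway during the basic and thermal steps and removes any competition between O7 and O4' in the etherification. The forward step only has to free one phenol with buffered fluoride, which endangers neither the prenyl group nor C2.

**C6–prenyl.** In 21 the bond between C6 and the prenyl CH2 is cut by a retro-Claisen shift to the O7 1,1-dimethylallyl ether 19, through dienone 20. Direct C-prenylation of a 5,7-dihydroxy ring would need base and gives mixtures of O- and C-alkylation. The [3,3] shift delivers a linear prenyl group intramolecularly to a position ortho to O7, and because C8 carries the methyl group only the shift to C6 can rearomatise. Ether 19 comes from alkyne 18 by semihydrogenation. Alkyne 18 comes from phenol 15 and 2-methylbut-3-yn-2-ol 16 through its trifluoroacetate 17, since a tertiary ether cannot be made by direct displacement but forms readily by copper-catalysed propargylic substitution. The chelated O5–H of 15 does not compete.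

**C2–aryl.** Phenol 15 is the deacetylated form of flavanone 14. In 14 the C2–C1' bond is cut to give chromone 8 and arylboronic acid 13. This cut places the formation of the only stereocenter on a flat, prochiral acceptor under catalyst control, and it avoids a chalcone cyclisation, which would again require a choice between ortho hydroxyls. It is placed after the oxygenation and before the prenylation, so that neither an alkene nor a free phenol is present when the arylpalladium species is formed.

**Boronic acid.** Compound 13 is cut at C–B to silyl ether 10 (through aryllithium 11 and borate 12), and 10 at O–Si to 4-bromophenol 9.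

**C5–O (key disconnection).** Chromone 8 is the acetate of phenol 7. In 7 the C5–O bond is cut to give 7-acetoxy-8-methylchromone 5; the forward reaction passes through aryl trifluoroacetate 6. The oxygen is inserted at this point and no other for two reasons. On ketone 1, before ring closure, hydroxylation would recreate two ortho hydroxyls and with them the regiochemical choice. After the aryl transfer, ring B and the C2 center would be exposed to a trivalent iodine oxidant in hot acid. Chromone 5 has no stereocenter, no alkene outside the pyranone and only one C–H bond ortho to the ketone.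

**Ring C.** Acetate 5 comes from phenol 4. In 4 the O1–C2 bond is cut to give enaminone 3, and the C2–C3 bond of 3 is cut to give ketone 1 and acetal 2. The ortho hydroxyl of 1 is the only one that can close, so the methyl group must end at C8.

## Alternatives that were turned down

**Alternative 1: ring A built last.** The C7–C8 and C4a–C5 bonds are cut, leaving the chiral dihydropyranone A2 and prenylmalonyl dichloride A3. In the forward key step a dienolate of A2 would be acylated twice by A3 under a hindered amine base and aromatise to A1.

- For: the methyl and prenyl groups arrive with the fragments, so no substitution on ring A and no late prenylation sequence is needed. A2 is within reach of a catalytic asymmetric hetero-Diels–Alder reaction. On convergence and step count this alternative is stronger than the chosen route.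
- Against: the dienolate must form at the ethyl CH2, but deprotonation at C3 competes and leads to beta-elimination of O1, which opens the ring and destroys the C2 configuration set earlier. Malonyl dichlorides with an alpha hydrogen give acyl ketenes with amines and acylate enols on oxygen, a path that usually ends in pyranones and not in a carbocycle. The acid released can add to the prenyl alkene.
- Comparison: the chosen strategy uses only bond formations known on this substrate class and sets C2 after ring A is complete.

**Alternative 2: aryl transfer to a finished ring A chromone.** The C2–C1' bond is cut last, giving the fully substituted chromone A5 and boronic acid A6. Enantioselective addition under a chiral pyridine-oxazoline complex of divalent palladium would give A4.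

- For: it is the same aryl transfer as in the chosen route, but only one deprotection follows it. It is the most convergent plan, and the stereocenter has the fewest later chances to racemise. On that point it is stronger than the chosen route.
- Against: A5 must first be made, and a hexasubstituted ring A with two different ortho hydroxyls brings back the closure problem that defines this target. The prenyl alkene would be exposed to a cationic arylpalladium species. The three MOM ethers of A4 must be removed by acid with the prenyl group between two phenols, where closure to a chroman competes.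
- Comparison: the chosen strategy gives an unambiguous ring A and keeps the alkene away from palladium and acid. It pays for this with five steps after the stereocenter is set, each of which must be run without racemisation.

**Alternative 3: carbene insertion into a benzylic ether C–H bond.** The C2–C3 bond is cut, giving diazoketone A8. A chiral dirhodium tetracarboxylate would generate a carbenoid at C3 that inserts into one of the two enantiotopic benzylic C–H bonds to give A7.

- For: ring C and the stereocenter form in one neutral step, and no chalcone equilibrium is possible at that step. On that point it is stronger than the chosen route.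
- Against: carbenoids of ortho-alkoxyaryl diazoketones are captured by the ether oxygen to give five-membered oxonium ylides, and a [1,2] shift of the benzyl group then gives a five-membered ring ketone. The insertion needed here forms a six-membered ring and is the slower path. An acceptor-only carbenoid is also poorly selective between enantiotopic hydrogens, and the prenyl alkene is a cyclopropanation partner. A8 needs a hexasubstituted benzoyl precursor, so ring A regiochemistry is not solved, and the route is longer.
- Comparison: the chosen strategy rests on firmer mechanistic ground for both ring closure and stereocontrol.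

Key step: step 4

Assumption: the facial model established for aryl transfer to cyclic enones with Pd(OCOCF3)2 and tert-butyl pyridine-oxazoline ligands is taken to hold for chromone 8. On that model (R)-4-tert-butyl-2-(pyridin-2-yl)-4,5-dihydrooxazole, written (R)-t-BuPyOx, should give the 2S flavanone; if the sense proves opposite, the ligand antipode is used.

## Route

Step 1
Reactants: 1 2,4-dihydroxy-3-methylacetophenone; 2 dimethylformamide dimethyl acetal
Product: 3 (E)-3-(dimethylamino)-1-(2,4-dihydroxy-3-methylphenyl)prop-2-en-1-one
Conditions: 2 (1.5 equiv), PhMe, 90 °C
Reagents that add atoms: none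
Why: Condensation of a methyl ketone with an amide acetal gives the E enaminone with loss of methanol; the acetal is kept near stoichiometric and the temperature below 100 °C so that O-methylation of the free para hydroxyl stays minor.

Step 2
Reactants: 3 (E)-3-(dimethylamino)-1-(2,4-dihydroxy-3-methylphenyl)prop-2-en-1-one
Product: 4 7-hydroxy-8-methylchromone (7-hydroxy-8-methyl-4H-chromen-4-one)
Conditions: conc. HCl, CH2Cl2, 40 °C
Reagents that add atoms: none
Why: Enaminone cyclisation to a chromone: acid-promoted oxa-Michael addition of the ortho hydroxyl and elimination of dimethylamine close ring C. The ketone has a single ortho hydroxyl, next to the methyl group, so O1 is bonded to C8a and the methyl group ends at C8 with no regioisomer possible.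

Step 3
Reactants: 4 7-hydroxy-8-methylchromone
Product: 5 7-acetoxy-8-methylchromone
Conditions: Ac2O, pyridine, DMAP (cat.), CH2Cl2, 0 °C to rt
Reagents that add atoms: acetic anhydride CC(=O)OC(C)=O
Why: Standard O-acylation of a phenol; the acetate lowers the electron density of ring A ahead of the oxidation and is stable to anhydrous acid.

Step 4
Reactants: 5 7-acetoxy-8-methylchromone
Product: 7 7-acetoxy-5-hydroxy-8-methylchromone, via aryl trifluoroacetate 6 (not isolated)
Conditions: [RuCl2(p-cymene)]2 (5 mol%), PhI(OCOCF3)2 (2 equiv), CF3CO2H/(CF3CO)2O, 80 °C; then H2O, rt
Reagents that add atoms: [bis(trifluoroacetoxy)iodo]benzene O=C(OI(OC(=O)C(F)(F)F)c1ccccc1)C(F)(F)F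
Why: The C4 carbonyl oxygen of 5 binds the cationic divalent ruthenium trifluoroacetate formed from [RuCl2(p-cymene)]2 in the acid medium, and carboxylate-assisted metalation of C5–H gives a five-membered ruthenacycle (Ru, O, C4, C4a, C5). PhI(OCOCF3)2 oxidises this to a tetravalent ruthenium aryl trifluoroacetate, and C–O reductive elimination gives aryl trifluoroacetate 6 and returns divalent ruthenium; water on work-up cleaves 6 at the acyl carbon and leaves the chelated phenol 7. The closest known reaction type is the ketone-directed ortho C–H hydroxylation of aryl ketones with divalent ruthenium or divalent palladium and a trivalent iodine oxidant in CF3CO2H/(CF3CO)2O, which has been applied to C5 of chromones and flavones. No ring is closed and no stereocenter is formed. The step needs site selectivity among C5–H, C6–H and the two pyranone C–H bonds: C5–H is the only C–H bond ortho to the ketone because the other ortho atom, C8a, carries O1; metalation at C3 would need a four-membered chelate; C6 and C2 are out of reach of a metal held at the carbonyl oxygen. It also needs chemoselectivity against oxidation of ring A by the iodine reagent, which the O7 acetate, the acyl group and the strongly acidic medium secure by keeping the ring electron-poor; the trifluoroacetate of 6 deactivates the ring further, so a second oxidation is not expected. Any acetate exchanged in the acid is of no consequence, because step 5 acylates both oxygens.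

Step 5
Reactants: 7 7-acetoxy-5-hydroxy-8-methylchromone
Product: 8 5,7-diacetoxy-8-methylchromone
Conditions: Ac2O, pyridine, DMAP (cat.), 40 °C
Reagents that add atoms: acetic anhydride CC(=O)OC(C)=O
Why: Acylation of the chelated O5–H under nucleophilic catalysis; masking it stops the peri hydroxy ketone from chelating palladium in step 8, and the two acetates make the chromone a better acceptor than ethers would.

Step 6
Reactants: 9 4-bromophenol
Product: 10 (4-bromophenoxy)triisopropylsilane
Conditions: i-Pr3SiCl, imidazole, DMF, rt
Reagents that add atoms: triisopropylsilyl chloride CC(C)[Si](Cl)(C(C)C)C(C)C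
Why: Standard silylation of a phenol; the bulky triisopropylsilyl ether is chosen because it should withstand the methanolic acid of step 9 and the amidine base of step 10.

Step 7
Reactants: 10 (4-bromophenoxy)triisopropylsilane
Product: 13 4-(triisopropylsilyloxy)phenylboronic acid, via aryllithium 11 (not isolated), via lithium triisopropoxyborate 12 (not isolated)
Conditions: n-BuLi, THF, −78 °C; B(Oi-Pr)3, −78 °C to rt; aq. HCl (1 M), 0 °C
Reagents that add atoms: triisopropyl borate CC(C)OB(OC(C)C)OC(C)C; water O
Why: Bromine–lithium exchange, trapping of aryllithium 11 as borate 12 and brief mild hydrolysis is the standard route to arylboronic acids; the aryl silyl ether is inert to n-BuLi at −78 °C and to short contact with dilute acid.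

Step 8
Reactants: 8 5,7-diacetoxy-8-methylchromone; 13 4-(triisopropylsilyloxy)phenylboronic acid
Product: 14 (2S)-5,7-diacetoxy-8-methyl-4'-(triisopropylsilyloxy)flavanone
Conditions: Pd(OCOCF3)2 (5 mol%), (R)-t-BuPyOx (6 mol%), NH4PF6 (30 mol%), H2O (5 equiv), 13 (2 equiv), ClCH2CH2Cl, 60 °C
Reagents that add atoms: none
Why: Enantioselective conjugate addition of an arylboronic acid to a chromone under divalent palladium: transmetalation gives a cationic arylpalladium pyridine-oxazoline complex, the C2=C3 bond inserts with aryl delivered to C2, and water protonates the palladium enolate at C3. The C2 center is set by the ligand, whose tert-butyl group blocks one orientation of the bound chromone so that the aryl group reaches one face; aryl acetates and the aryl silyl ether are inert to the weakly acidic aqueous medium.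

Step 9
Reactants: 14 (2S)-5,7-diacetoxy-8-methyl-4'-(triisopropylsilyloxy)flavanone
Product: 15 (2S)-5,7-dihydroxy-8-methyl-4'-(triisopropylsilyloxy)flavanone
Conditions: HCl (1.25 M in MeOH), THF, rt to 40 °C
Reagents that add atoms: none
Why: Acid-catalysed transesterification removes both aryl acetates as methyl acetate. Acid is used rather than base because a flavanone without free phenols would be open to base-induced retro-oxa-Michael ring opening, and the hindered aryl triisopropylsilyl ether is expected to survive methanolic acid.

Step 10
Reactants: 15 (2S)-5,7-dihydroxy-8-methyl-4'-(triisopropylsilyloxy)flavanone; 16 2-methylbut-3-yn-2-ol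
Product: 18 (2S)-5-hydroxy-8-methyl-7-(2-methylbut-3-yn-2-yloxy)-4'-(triisopropylsilyloxy)flavanone, via propargyl trifluoroacetate 17 (not isolated)
Conditions: 16, (CF3CO)2O, DBU, MeCN, −5 °C; then 15, CuCl2·2H2O (1 mol%), DBU (1.1 equiv), MeCN, −5 to 0 °C
Reagents that add atoms: none
Why: Copper-catalysed propargylic substitution: the copper acetylide of 17 ionises and the phenoxide attacks the tertiary carbon, the standard way to make aryl 1,1-dimethylpropargyl ethers. O7–H is the most acidic hydroxyl and reacts, while O5–H is held in the chelate to the ketone. The O7 phenoxide is conjugated to C4 and so suppresses enolisation toward C3 and ring opening, and the silyl ether on O4' blocks the quinone methide pathway.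

Step 11
Reactants: 18 (2S)-5-hydroxy-8-methyl-7-(2-methylbut-3-yn-2-yloxy)-4'-(triisopropylsilyloxy)flavanone
Product: 19 (2S)-5-hydroxy-8-methyl-7-(2-methylbut-3-en-2-yloxy)-4'-(triisopropylsilyloxy)flavanone
Conditions: H2 (1 atm), Pd/CaCO3 poisoned with Pb(OAc)2 (Lindlar catalyst), quinoline, EtOAc, rt
Reagents that add atoms: none
Why: Semihydrogenation of a terminal alkyne on poisoned palladium stops at the alkene when hydrogen uptake is monitored; the aryl ketone and the benzylic C2–O1 bond are not reduced under these conditions.

Step 12
Reactants: 19 (2S)-5-hydroxy-8-methyl-7-(2-methylbut-3-en-2-yloxy)-4'-(triisopropylsilyloxy)flavanone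
Product: 21 (2S)-5,7-dihydroxy-8-methyl-6-(3-methylbut-2-enyl)-4'-(triisopropylsilyloxy)flavanone, via cyclohexadienone 20 (not isolated)
Conditions: o-xylene (degassed), 130 °C
Reagents that add atoms: none
Why: Aromatic Claisen rearrangement: the [3,3] shift of the tertiary allyl ether forms the C6–CH2 bond and turns the 1,1-dimethylallyl group into a linear prenyl group, and dienone 20 tautomerises to the phenol. A shift to C8 gives a dienone that cannot enolise because of the methyl group and reverts, so C6 is the only productive site. The medium is neutral, and tertiary allyl aryl ethers rearrange well below the temperature needed for simple allyl ethers, which limits thermal stress on C2.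

Step 13
Reactants: 21 (2S)-5,7-dihydroxy-8-methyl-6-(3-methylbut-2-enyl)-4'-(triisopropylsilyloxy)flavanone
Product: 22 (2S)-5,7,4'-trihydroxy-8-methyl-6-prenylflavanone (the target)
Conditions: Bu4NF, AcOH (1:1), THF, 0 °C
Reagents that add atoms: none
Why: Fluoride cleaves the aryl silyl ether; buffering with acetic acid keeps the phenols protonated so that no 4'-phenoxide can open ring C, and no acid strong enough to cyclise the prenyl group onto O5 or O7 is present.

## Compound list

1 | 2,4-dihydroxy-3-methylacetophenone | CC(=O)c1ccc(O)c(C)c1O | starting material
2 | dimethylformamide dimethyl acetal | COC(OC)N(C)C | starting material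
3 | (E)-3-(dimethylamino)-1-(2,4-dihydroxy-3-methylphenyl)prop-2-en-1-one | CN(C)/C=C/C(=O)c1ccc(O)c(C)c1O | intermediate
4 | 7-hydroxy-8-methylchromone | O=C1C=COc2c(C)c(O)ccc12 | intermediate
5 | 7-acetoxy-8-methylchromone | CC(=O)Oc1c(C)c2c(cc1)C(=O)C=CO2 | intermediate
6 | 7-acetoxy-8-methyl-5-(trifluoroacetoxy)chromone | CC(=O)Oc1c(C)c2c(c(OC(=O)C(F)(F)F)c1)C(=O)C=CO2 | intermediate
7 | 7-acetoxy-5-hydroxy-8-methylchromone | CC(=O)Oc1c(C)c2c(c(O)c1)C(=O)C=CO2 | intermediate
8 | 5,7-diacetoxy-8-methylchromone | CC(=O)Oc1c(C)c2c(c(OC(C)=O)c1)C(=O)C=CO2 | intermediate
9 | 4-bromophenol | Oc1ccc(Br)cc1 | starting material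
10 | (4-bromophenoxy)triisopropylsilane | CC(C)[Si](Oc1ccc(Br)cc1)(C(C)C)C(C)C | intermediate
11 | [4-(triisopropylsilyloxy)phenyl]lithium | [Li]c1ccc(O[Si](C(C)C)(C(C)C)C(C)C)cc1 | intermediate
12 | lithium triisopropoxy[4-(triisopropylsilyloxy)phenyl]borate | [Li+].CC(C)O[B-](OC(C)C)(OC(C)C)c1ccc(O[Si](C(C)C)(C(C)C)C(C)C)cc1 | intermediate
13 | 4-(triisopropylsilyloxy)phenylboronic acid | CC(C)[Si](Oc1ccc(B(O)O)cc1)(C(C)C)C(C)C | intermediate
14 | (2S)-5,7-diacetoxy-8-methyl-4'-(triisopropylsilyloxy)flavanone | CC(=O)Oc1c(C)c2c(c(OC(C)=O)c1)C(=O)C[C@@H](c1ccc(O[Si](C(C)C)(C(C)C)C(C)C)cc1)O2 | intermediate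
15 | (2S)-5,7-dihydroxy-8-methyl-4'-(triisopropylsilyloxy)flavanone | Oc1c(C)c2c(c(O)c1)C(=O)C[C@@H](c1ccc(O[Si](C(C)C)(C(C)C)C(C)C)cc1)O2 | intermediate
16 | 2-methylbut-3-yn-2-ol | CC(C)(O)C#C | starting material
17 | 2-methylbut-3-yn-2-yl trifluoroacetate | CC(C)(OC(=O)C(F)(F)F)C#C | intermediate
18 | (2S)-5-hydroxy-8-methyl-7-(2-methylbut-3-yn-2-yloxy)-4'-(triisopropylsilyloxy)flavanone | C#CC(C)(C)Oc1c(C)c2c(c(O)c1)C(=O)C[C@@H](c1ccc(O[Si](C(C)C)(C(C)C)C(C)C)cc1)O2 | intermediate
19 | (2S)-5-hydroxy-8-methyl-7-(2-methylbut-3-en-2-yloxy)-4'-(triisopropylsilyloxy)flavanone | C=CC(C)(C)Oc1c(C)c2c(c(O)c1)C(=O)C[C@@H](c1ccc(O[Si](C(C)C)(C(C)C)C(C)C)cc1)O2 | intermediate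
20 | (2S)-5-hydroxy-8-methyl-6-(3-methylbut-2-enyl)-2-[4-(triisopropylsilyloxy)phenyl]-2,3-dihydrochromene-4,7(6H)-dione | CC(C)=CCC1C(=O)C(C)=C2O[C@H](c3ccc(O[Si](C(C)C)(C(C)C)C(C)C)cc3)CC(=O)C2=C1O | intermediate
21 | (2S)-5,7-dihydroxy-8-methyl-6-(3-methylbut-2-enyl)-4'-(triisopropylsilyloxy)flavanone | CC(C)=CCc1c(O)c(C)c2c(c1O)C(=O)C[C@@H](c1ccc(O[Si](C(C)C)(C(C)C)C(C)C)cc1)O2 | intermediate
22 | (2S)-5,7,4'-trihydroxy-8-methyl-6-prenylflavanone | CC(C)=CCc1c(O)c(C)c2c(c1O)C(=O)C[C@@H](c1ccc(O)cc1)O2 | target

## Step count and risk

Total step count: 13. Longest linear sequence: 11 steps (steps 1 to 5 and 8 to 13); steps 6 and 7 form the two-step branch to boronic acid 13.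

**Step 4 (key step).** The most likely failure is oxidative degradation of ring A or of the pyranone double bond by the trivalent iodine reagent in competition with a slow metalation, since the pyranone carbonyl is partly protonated in the acid and binds ruthenium less well than a simple aryl ketone. Partial exchange of the acetate can also occur, but that converges in step 5.
Fallback, from 5 to 7, with halogen in place of oxygen in the C–H functionalisation: ketone-directed ortho bromination with Pd(OAc)2 (cat.), N-bromosuccinimide and CF3SO3H in ClCH2CH2Cl should give 7-acetoxy-5-bromo-8-methylchromone F1. Miyaura borylation (B2pin2, PdCl2(dppf), KOAc, dioxane, 80 °C) should give 7-acetoxy-8-methyl-5-(4,4,5,5-tetramethyl-1,3,2-dioxaborolan-2-yl)chromone F2. Oxidation with NaBO3·4H2O in THF/H2O at rt should give 7; if the acetate is lost there, step 5 still leads to 8.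

**Step 8.** The likely problems are slow insertion into a doubly oxygenated chromone with competing protodeboronation of the electron-rich boronic acid, or insufficient facial selectivity.
Fallback, from 8 and 13 back to 14, by resolution in place of asymmetric induction: aryl transfer with Pd(OCOCF3)2 and achiral 2,2'-bipyridine should give racemic 5,7-diacetoxy-8-methyl-4'-(triisopropylsilyloxy)flavanone F3. Kinetic resolution by asymmetric transfer hydrogenation with RuCl(p-cymene)[(R,R)-TsDPEN], or its antipode if that is the one that reduces the 2R ketone, and HCO2H/Et3N should convert the 2R enantiomer into (2R,4R)-5,7-diacetoxy-8-methyl-4'-(triisopropylsilyloxy)flavan-4-ol F4, which is separated. The unreduced 2S ketone is 14.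

**Step 10.** Substitution at the hindered, weakly nucleophilic O7 phenoxide next to the C8 methyl group may be slow, so that elimination of the activated propargyl ester or base-induced opening of ring C competes.
Fallback, from 15 directly to 19, under neutral conditions and without the alkyne, so that step 11 and its risk of over-reduction also disappear: 2-methylbut-3-en-2-yl isobutyl carbonate F5, made from 2-methylbut-3-en-2-ol and isobutyl chloroformate, is ionised by Pd(PPh3)4 in THF at 0 °C. Zerovalent palladium gives a dimethylallyl palladium cation with loss of carbon dioxide, and the phenoxide formed by the released alkoxide attacks the more substituted terminus to give 19.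

**Step 12.** Thermal ionisation of the tertiary allyl ether with loss of the C5 unit would return 15. Slow thermal opening of ring C would erode the configuration at C2.
Fallback, from 15 to 21, by cross-coupling in place of the sigmatropic shift: N-iodosuccinimide in DMF at 0 °C should iodinate C6, the only free position of ring A, to give (2S)-5,7-dihydroxy-6-iodo-8-methyl-4'-(triisopropylsilyloxy)flavanone F6. Stille coupling with tributyl(3-methylbut-2-enyl)stannane and Pd(PPh3)4 in DMF at 80 °C should give 21.

**Step 1.** The acetal is also a methylating agent, and O-methylation of the free para hydroxyl would carry a methyl ether into the route that cannot be removed selectively.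
Fallback, from 1 to 4, by Claisen formylation in place of the enaminone: NaH (3.5 equiv) and ethyl formate in THF at 0 °C to rt formylate the methyl ketone, and on acidification the product closes to the hemiacetal 2,7-dihydroxy-8-methylchroman-4-one F7. Warming in AcOH with catalytic HCl dehydrates it to 4.

## Further compounds

F1 | step 4 | 7-acetoxy-5-bromo-8-methylchromone | CC(=O)Oc1c(C)c2c(c(Br)c1)C(=O)C=CO2
F2 | step 4 | 7-acetoxy-8-methyl-5-(4,4,5,5-tetramethyl-1,3,2-dioxaborolan-2-yl)chromone | CC(=O)Oc1c(C)c2c(c(B3OC(C)(C)C(C)(C)O3)c1)C(=O)C=CO2
F3 | step 8 | racemic 5,7-diacetoxy-8-methyl-4'-(triisopropylsilyloxy)flavanone | CC(=O)Oc1c(C)c2c(c(OC(C)=O)c1)C(=O)CC(c1ccc(O[Si](C(C)C)(C(C)C)C(C)C)cc1)O2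
F4 | step 8 | (2R,4R)-5,7-diacetoxy-8-methyl-4'-(triisopropylsilyloxy)flavan-4-ol | CC(=O)Oc1c(C)c2c(c(OC(C)=O)c1)[C@H](O)C[C@H](c1ccc(O[Si](C(C)C)(C(C)C)C(C)C)cc1)O2
F5 | step 10 | 2-methylbut-3-en-2-yl isobutyl carbonate | C=CC(C)(C)OC(=O)OCC(C)C
F6 | step 12 | (2S)-5,7-dihydroxy-6-iodo-8-methyl-4'-(triisopropylsilyloxy)flavanone | Oc1c(C)c2c(c(O)c1I)C(=O)C[C@@H](c1ccc(O[Si](C(C)C)(C(C)C)C(C)C)cc1)O2
F7 | step 1 | 2,7-dihydroxy-8-methylchroman-4-one | O=C1CC(O)Oc2c(C)c(O)ccc12
A1 | alternative 1 | (2S)-4'-(tert-butyldimethylsilyloxy)-5,7-dihydroxy-8-methyl-6-prenylflavanone | CC(C)=CCc1c(O)c(C)c2c(c1O)C(=O)C[C@@H](c1ccc(O[Si](C)(C)C(C)(C)C)cc1)O2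
A2 | alternative 1 | (2S)-2-[4-(tert-butyldimethylsilyloxy)phenyl]-6-ethyl-2,3-dihydro-4H-pyran-4-one | CCC1=CC(=O)C[C@@H](c2ccc(O[Si](C)(C)C(C)(C)C)cc2)O1
A3 | alternative 1 | 2-(3-methylbut-2-enyl)malonyl dichloride | CC(C)=CCC(C(=O)Cl)C(=O)Cl
A4 | alternative 2 | (2S)-5,7,4'-tris(methoxymethoxy)-8-methyl-6-prenylflavanone | CC(C)=CCc1c(OCOC)c(C)c2c(c1OCOC)C(=O)C[C@@H](c1ccc(OCOC)cc1)O2
A5 | alternative 2 | 5,7-bis(methoxymethoxy)-8-methyl-6-prenylchromone | CC(C)=CCc1c(OCOC)c(C)c2c(c1OCOC)C(=O)C=CO2
A6 | alternative 2 | 4-(methoxymethoxy)phenylboronic acid | COCOc1ccc(B(O)O)cc1
A7 | alternative 3 | (2S)-5,7,4'-tris(tert-butyldimethylsilyloxy)-8-methyl-6-prenylflavanone | CC(C)=CCc1c(O[Si](C)(C)C(C)(C)C)c(C)c2c(c1O[Si](C)(C)C(C)(C)C)C(=O)C[C@@H](c1ccc(O[Si](C)(C)C(C)(C)C)cc1)O2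
A8 | alternative 3 | 2-diazo-1-[2-[4-(tert-butyldimethylsilyloxy)benzyloxy]-4,6-bis(tert-butyldimethylsilyloxy)-3-methyl-5-prenylphenyl]ethanone | CC(C)=CCc1c(O[Si](C)(C)C(C)(C)C)c(C)c(OCc2ccc(O[Si](C)(C)C(C)(C)C)cc2)c(C(=O)C=[N+]=[N-])c1O[Si](C)(C)C(C)(C)C
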